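Reckon target as the lower of two lines, a clock and a ceiling, for flasks that differ in catalyst.

| flask | substrate | coupling partner | protic impurity | free catalyst | added ligand | remark | time |
|---|---|---|---|---|---|---|---|
| birch | 0.16 M | 0.168 M | 3.2 mM | 4.1 mM | 3.8 mM | run made earlier |  |
| elm | 0.16 M | 0.168 M | 3.2 mM | 43 mM | 3.8 mM | run made earlier |  |
| west | 0.16 M | 0.168 M | 3.20 mM | 3.0 mM | 3.8 mM |  | 4.0 d |
| north | 0.16 M | 0.168 M | 3.20 mM | 10 mM | 3.8 mM |  | 4.0 d |
| north-east | 0.16 M | 0.168 M | 3.20 mM | 30 mM | 3.8 mM |  | 4.0 d |

| run | time / h | target / % | substrate / % |
|---|---|---|---|
| birch | 12.0 | 8.7 | 89.6 |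
| birch | 25.0 | 16.6 | 80.5 |
| birch | 40.0 | 25.6 | 72.4 |
| birch | 50.0 | 31.0 | 66.1 |
| elm | 4.00 | 23.7 | 50.2 |
| elm | 8.00 | 44.4 | 29.6 |
| elm | 20.0 | 75.8 | 0.2 |
| elm | 50.0 | 76.6 | 0 |

(each reading ± 0.5 percentage points)
- amount of target at the end, in percent of the substrate charged for west, north, north-east, in this order
- how the row runs (hardly changes / falls all the way / rises, then falls / falls, then rises / rises all the way)
- what was read earlier has a scatter of 0.5 percentage points, one standard deviation
- "hardly changes" means that all values lie within two and a half points (for a concentration: within two and a half percent of the largest)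

1. Turn up the catalyst. By hand, this gives more rounds per hour but also more substrate that never comes out as target. Elm ends at 76.6%, which reads as 0.871 of substrate lost per unit of catalyst fraction. So take the ceiling as one minus this figure times the catalyst fraction.

2. Turn up the time. By hand, target grows until substrate is used up, and elm holds 0.2% of substrate at 20.0 h while target goes from 75.8% there to 76.6% at 50.0 h. A fall first-order in substrate does not fit, though: carried on from elm's first two readings, it leaves 6.07% at 20.0 h, more than the reading. Take the coupling partner as the clock instead (pseudo-first-order at fixed catalyst), with its charge at 1.05 of the substrate charge.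

3. Birch at 50.0 h gives 0.273 /h, the clock rate: the fraction of remaining coupling partner used per hour, per unit of catalyst fraction. On elm at 8.00 h it gives 46.6% against the reading 44.4%.

4. Apply both lines at 4.0 d. West has ceiling 98.4% and clock 40.8%, and the clock is lower than the ceiling. North has ceiling 94.6% and clock 84.6%, and the clock is again lower than the ceiling. North-east has ceiling 83.7%, lower than its clock. My row therefore rises, then falls, and the fall is 0.90 percentage points.

5. The forecast says 41%, 92%, 83%, rises, then falls. Of north it says “it should be essentially finished”, and its value for north is 7.4 points higher than my clock.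

The flask gives 41.5%, 86.8%, 83.2%, rises, then falls.

    substrate + free catalyst → catalyst intermediate A (k = 542 /M/h)
    catalyst intermediate C ⇌ free catalyst + target (K = 0.190 M, k = 1.40 /h)
    coupling partner + catalyst intermediate B ⇌ catalyst intermediate C (K = 2.09 /M, k = 14.1 /M/h)
    free catalyst + added ligand ⇌ idle complex, settled at all times (K = 123 /M)
    catalyst intermediate A → catalyst intermediate B (k = 2.87 /h)
    coupling partner + protic impurity → quenched reagent (k = 16.0 /M/h)

North ends with 7.07% of its substrate still there. The row turns at 13 mM of free catalyst, and at that charge the clock gives 93.0% and the ceiling 92.8%. On west at 2.00 d the clock gives 22.9%, and the flask holds 22.7% of target.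

(The runs were computed on assumed constants; the scatter is artificial.)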